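**Retrosynthetic overview**
- The target comes from its 15-acetate by selective methanolysis of the primary allylic acetate.
- Key disconnection at C7–O: the 6β-acyloxy/7α-hydroxy pair comes from a ring-B 6-acyloxy-6,8-diene (dienyl isovalerate) plus water, added anti-Markovnikov across C6=C7 from the α face; this sets C6 and C7.
- The dienyl isovalerate comes from the 6-oxo-Δ7 enone (O-acylation of its extended dienolate), and the enone from the Δ7 alkene by allylic C–H oxidation at C6.
- The Δ7 alkene with the (13E)-15-acetoxy side chain comes from (−)-sclareol: [3,3] transposition of the tertiary allylic acetate, then 8-acetate elimination and alkene isomerisation.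
- Ring order: no ring is formed; rings A and B, with C5 and C10, are taken intact from sclareol.

Assumption: the SMILES is read as the normal-series labdane 6β-(3-methylbutanoyloxy)labda-8,13E-diene-7α,15-diol (5S,6S,7S,10S, labdane numbering; 5α-H, 10β-CH3).

**Step 1**
Reactants: 1 (−)-sclareol
Product: 2 sclareol diacetate
Conditions: AcCl (4 equiv), N,N-dimethylaniline (5 equiv), CH2Cl2, 0 °C to rt, 24 h
Reagents that add atoms: acetyl chloride, CC(=O)Cl
Why: Ester formation at both tertiary hydroxyls with acetyl chloride buffered by the weak base N,N-dimethylaniline, which avoids ionising the tertiary allylic centre; no stereocentre is touched.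

**Step 2**
Reactants: 2 sclareol diacetate
Product: 3 (13E)-labd-13-ene-8α,15-diyl diacetate
Conditions: PdCl2(MeCN)2 (5 mol%), THF, rt, 2 h
Reagents that add atoms: none
Why: Divalent-palladium-catalysed [3,3] transposition of the tertiary allylic acetate (cyclisation-induced rearrangement through a six-membered acetoxonium) runs to the primary acetate with the trisubstituted alkene, 13E being the major isomer; the minor 13Z isomer is removed on AgNO3-impregnated silica and re-equilibrated with the same catalyst, and the saturated 8-acetate cannot react.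

**Step 3**
Reactants: 3 (13E)-labd-13-ene-8α,15-diyl diacetate
Product: 4 labda-8(17),13E-dien-15-yl acetate
Conditions: 2,4,6-collidine, reflux (about 170 °C), 8 h
Reagents that add atoms: none
Why: Thermal syn-elimination of acetic acid from the tertiary 8α-acetate (ester pyrolysis) takes mainly a freely rotating C17 hydrogen, so the exocyclic alkene dominates; the lesser Δ7 co-product is compound 5 itself, so the crude mixture goes on to step 4, and the primary allylic acetate and C9 are unaffected.

**Step 4**
Reactants: 4 labda-8(17),13E-dien-15-yl acetate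
Product: 5 labda-7,13E-dien-15-yl acetate
Conditions: Co(salen)Cl (3 mol%; trivalent cobalt chloride complex of N,N′-bis(3,5-di-tert-butylsalicylidene)-1,2-cyclohexanediamine), PhSiH3 (6 mol%), benzene, rt, 12 h
Reagents that add atoms: none
Why: Cobalt-hydride hydrogen-atom-transfer alkene isomerisation: a hydrogen atom adds to C17, the tertiary C8 radical returns its less hindered C7 hydrogen to cobalt, and the double bond moves one position into the ring; trisubstituted alkenes (Δ7, Δ13) are not substrates and the 9α-hydrogen is untouched.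

**Step 5**
Reactants: 5 labda-7,13E-dien-15-yl acetate
Product: 6 6-oxolabda-7,13E-dien-15-yl acetate
Conditions: CrO3 (12 equiv), 3,5-dimethylpyrazole (12 equiv), CH2Cl2, −20 °C, 4 h
Reagents that add atoms: chromium trioxide, O=[Cr](=O)=O
Why: Allylic C–H oxidation with the CrO3·3,5-dimethylpyrazole complex converts the ring methylene on the CH end of the trisubstituted alkene (C6, the counterpart of C7 in the Δ5-steroid to 7-ketone oxidation) into the enone without moving the alkene; the C13 alkene is deactivated by its allylic acetate and C5 is not epimerised at −20 °C.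

**Step 6**
Reactants: 6 6-oxolabda-7,13E-dien-15-yl acetate; 7 3-methylbutanoic anhydride
Product: 9 15-acetoxylabda-6,8,13E-trien-6-yl 3-methylbutanoate, via potassium dienolate 8 (not isolated)
Conditions: KH (1.1 equiv), t-BuOH (5 mol%), THF, 0 °C to rt, 1 h; then 7 (1.5 equiv), −78 to 0 °C
Reagents that add atoms: none
Why: Thermodynamic γ-deprotonation (t-BuOH as proton shuttle) gives the fully conjugated endocyclic dienolate, in which C9 becomes sp2 and C5 is not involved, and O-acylation of this hindered potassium dienolate (enol ester formation) puts the isovaleryl group on O6 before C6 is a stereocentre; the far less acidic primary acetate survives.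

**Step 7**
Reactants: 9 15-acetoxylabda-6,8,13E-trien-6-yl 3-methylbutanoate
Product: 10 15-acetoxy-7α-hydroxylabda-8,13E-dien-6β-yl 3-methylbutanoate
Conditions: 9-mesityl-10-methylacridinium tetrafluoroborate (5 mol%), 2-phenylmalononitrile (30 mol%), H2O (20 equiv), MeCN/1,2-dichloroethane 1:1, 450 nm LEDs, rt, N2
Reagents that add atoms: water, O
Why: Proposed new method: acridinium photoredox anti-Markovnikov hydration of a 1-acyloxy-1,3-diene, in which the excited acridinium (about +2.0 volts against SCE) oxidises only the ring diene (estimated +1.4 to +1.6 volts; the allylic-acetate alkene at C13 lies above +2.0 volts), water adds to the radical cation at C7 (the only unsubstituted sp2 carbon and the position β to the acyloxy oxygen, C9 being fully substituted and neopentylic) from the α face away from the 10β-methyl, and the tertiary α-acyloxy radical at C6 then takes a hydrogen atom from 2-phenylmalononitrile on the open α face (the β face is closed by the syn-axial 4β- and 10β-methyls, as in hydride reductions of 6-ketones), giving the trans-diaxial 6β-ester/7α-alcohol with the acyl group never leaving O6; the closest known reaction type is the acridinium/hydrogen-atom-donor anti-Markovnikov hydration and hydroacyloxylation of styrenes and trisubstituted alkenes through alkene radical cations, not yet shown on dienyl esters.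

**Step 8**
Reactants: 10 15-acetoxy-7α-hydroxylabda-8,13E-dien-6β-yl 3-methylbutanoate
Product: 11 7α,15-dihydroxylabda-8,13E-dien-6β-yl 3-methylbutanoate
Conditions: K2CO3 (0.3 equiv), MeOH, 0 °C, 2 h
Reagents that add atoms: none
Why: Base-catalysed methanolysis (transesterification) cleaves the unhindered primary allylic acetate quickly, while the axial 6β-isovalerate, flanked by the syn-axial 4β- and 10β-methyls, is untouched and cannot migrate to the trans-diaxial 7α-hydroxyl; no stereocentre is affected.

**Compound list**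
1 | (−)-sclareol, (13R)-labd-14-ene-8α,13-diol | C=C[C@](C)(O)CC[C@@H]1[C@@]2(C)CCCC(C)(C)[C@@H]2CC[C@@]1(C)O | starting material
2 | sclareol diacetate, (13R)-labd-14-ene-8α,13-diyl diacetate | C=C[C@](C)(OC(C)=O)CC[C@@H]1[C@@]2(C)CCCC(C)(C)[C@@H]2CC[C@@]1(C)OC(C)=O | intermediate
3 | (13E)-labd-13-ene-8α,15-diyl diacetate | CC(=O)OC/C=C(\C)CC[C@@H]1[C@@]2(C)CCCC(C)(C)[C@@H]2CC[C@@]1(C)OC(C)=O | intermediate
4 | labda-8(17),13E-dien-15-yl acetate | CC(=O)OC/C=C(\C)CC[C@@H]1[C@@]2(C)CCCC(C)(C)[C@@H]2CCC1=C | intermediate
5 | labda-7,13E-dien-15-yl acetate | CC(=O)OC/C=C(\C)CC[C@@H]1[C@@]2(C)CCCC(C)(C)[C@@H]2CC=C1C | intermediate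
6 | 6-oxolabda-7,13E-dien-15-yl acetate | CC(=O)OC/C=C(\C)CC[C@@H]1[C@@]2(C)CCCC(C)(C)[C@@H]2C(=O)C=C1C | intermediate
7 | 3-methylbutanoic anhydride (isovaleric anhydride) | CC(C)CC(=O)OC(=O)CC(C)C | starting material
8 | potassium 15-acetoxylabda-6,8,13E-trien-6-olate | CC1=C(CC/C(C)=C/COC(C)=O)[C@@]2(C)CCCC(C)(C)[C@@H]2C([O-])=C1.[K+] | intermediate
9 | 15-acetoxylabda-6,8,13E-trien-6-yl 3-methylbutanoate | CC1=C(CC/C(C)=C/COC(C)=O)[C@@]2(C)CCCC(C)(C)[C@@H]2C(OC(=O)CC(C)C)=C1 | intermediate
10 | 15-acetoxy-7α-hydroxylabda-8,13E-dien-6β-yl 3-methylbutanoate | CC1=C(CC/C(C)=C/COC(C)=O)[C@@]2(C)CCCC(C)(C)[C@@H]2[C@H](OC(=O)CC(C)C)[C@H]1O | intermediate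
11 | 7α,15-dihydroxylabda-8,13E-dien-6β-yl 3-methylbutanoate (CNP0173680.1) | CC1=C(CC/C(C)=C/CO)[C@@]2(C)CCCC(C)(C)[C@@H]2[C@H](OC(=O)CC(C)C)[C@H]1O | target

**Step count**
Total steps: 8. Longest linear sequence: 8 steps (1 to 11).

**Steps most likely to fail**

Step 7 (the proposed new step). Water may add at C9 or at the ester carbonyl (which returns enone 6), the face selectivity at C7 may be modest, and the product alkene may be re-oxidised on long irradiation. The fallback uses known chemistry, sets out from enone 6 and comes back to the route at target 11. Potassium dienolate 8, made from 6 as in step 6, is hydroxylated at C7 with 2-(phenylsulfonyl)-3-phenyloxaziridine (THF, −78 °C; α-carbon attack of the extended dienolate from the α face) to give 15-acetoxy-7α-hydroxylabda-8,13E-dien-6-one F1. Ac2O with DMAP in pyridine gives 6-oxolabda-8,13E-diene-7α,15-diyl diacetate F2. NaBH4 in MeOH/CH2Cl2 at 0 °C delivers hydride to the 6-ketone from the α face to give 6β-hydroxylabda-8,13E-diene-7α,15-diyl diacetate F3. Anhydride 7 with DMAP in pyridine at 80 °C acylates the 6β-hydroxyl to give 7α,15-diacetoxylabda-8,13E-dien-6β-yl 3-methylbutanoate F4. K2CO3 in MeOH at rt, monitored, removes both acetates and leaves the hindered 6β-isovalerate, giving 11.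

Step 5. Hexavalent chromium may also attack the tertiary allylic C9–H or the side-chain allylic positions. The fallback sets out from alkene 5 and comes back at enone 6. mCPBA with NaHCO3 (CH2Cl2, 0 °C) epoxidises the ring alkene from the α face, the C13 alkene being deactivated by its allylic acetate, to give 7α,8α-epoxylabd-13E-en-15-yl acetate F5. PhSeNa (sodium benzeneselenolate, from (PhSe)2 and NaBH4, EtOH/THF, 50 °C) opens the epoxide at C7 with inversion to 8α-hydroxy-7β-(phenylselanyl)labd-13E-en-15-yl acetate F6. H2O2 (THF, 0 °C to rt) gives 8α-hydroxy-7β-(phenylseleninyl)labd-13E-en-15-yl acetate F7, which undergoes syn-elimination toward C6 (C8 carries no hydrogen) to 8α-hydroxylabda-6,13E-dien-15-yl acetate F8. Pyridinium chlorochromate, (C5H5NH)[CrO3Cl], in CH2Cl2 at rt then effects the oxidative [3,3] transposition of this tertiary allylic alcohol (Babler–Dauben oxidation) to 6.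

Step 3. The pyrolysis may give too much of the tetrasubstituted Δ8(9) isomer, which step 4 does not convert, or may degrade the allylic acetate. The fallback sets out from diacetate 3 and comes back at alkene 4. KOH in MeOH at reflux saponifies both acetates to labd-13E-ene-8α,15-diol F9. Ac2O in pyridine (0 °C to rt) acetylates only the primary allylic hydroxyl to give 8α-hydroxylabd-13E-en-15-yl acetate F10. SOCl2 with pyridine (CH2Cl2, −78 °C) dehydrates the tertiary alcohol by E2 through its chlorosulfite; no ring hydrogen is antiperiplanar to the equatorial leaving group, so the proton is taken from C17 and exocyclic alkene 4 results.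

**Further compounds**
F1 | step 7 | 15-acetoxy-7α-hydroxylabda-8,13E-dien-6-one | CC1=C(CC/C(C)=C/COC(C)=O)[C@@]2(C)CCCC(C)(C)[C@@H]2C(=O)[C@H]1O
F2 | step 7 | 6-oxolabda-8,13E-diene-7α,15-diyl diacetate | CC1=C(CC/C(C)=C/COC(C)=O)[C@@]2(C)CCCC(C)(C)[C@@H]2C(=O)[C@H]1OC(C)=O
F3 | step 7 | 6β-hydroxylabda-8,13E-diene-7α,15-diyl diacetate | CC1=C(CC/C(C)=C/COC(C)=O)[C@@]2(C)CCCC(C)(C)[C@@H]2[C@H](O)[C@H]1OC(C)=O
F4 | step 7 | 7α,15-diacetoxylabda-8,13E-dien-6β-yl 3-methylbutanoate | CC1=C(CC/C(C)=C/COC(C)=O)[C@@]2(C)CCCC(C)(C)[C@@H]2[C@H](OC(=O)CC(C)C)[C@H]1OC(C)=O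
F5 | step 5 | 7α,8α-epoxylabd-13E-en-15-yl acetate | CC(=O)OC/C=C(\C)CC[C@@H]1[C@@]2(C)CCCC(C)(C)[C@@H]2C[C@H]3O[C@]31C
F6 | step 5 | 8α-hydroxy-7β-(phenylselanyl)labd-13E-en-15-yl acetate | CC(=O)OC/C=C(\C)CC[C@@H]1[C@@]2(C)CCCC(C)(C)[C@@H]2C[C@H]([Se]c3ccccc3)[C@@]1(C)O
F7 | step 5 | 8α-hydroxy-7β-(phenylseleninyl)labd-13E-en-15-yl acetate | CC(=O)OC/C=C(\C)CC[C@@H]1[C@@]2(C)CCCC(C)(C)[C@@H]2C[C@H]([Se](=O)c3ccccc3)[C@@]1(C)O
F8 | step 5 | 8α-hydroxylabda-6,13E-dien-15-yl acetate | CC(=O)OC/C=C(\C)CC[C@@H]1[C@@]2(C)CCCC(C)(C)[C@@H]2C=C[C@@]1(C)O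
F9 | step 3 | labd-13E-ene-8α,15-diol | OC/C=C(\C)CC[C@@H]1[C@@]2(C)CCCC(C)(C)[C@@H]2CC[C@@]1(C)O
F10 | step 3 | 8α-hydroxylabd-13E-en-15-yl acetate | CC(=O)OC/C=C(\C)CC[C@@H]1[C@@]2(C)CCCC(C)(C)[C@@H]2CC[C@@]1(C)O
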